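A direct plan would buy the central ring: 5-bromobenzene-1,3-diol A1 would be O-alkylated twice with 4-methoxybenzyl chloride to give 1-bromo-3,5-bis[(4-methoxybenzyl)oxy]benzene A2, the 4-methoxyphenethyl arm would be attached by hydroboration and B-alkyl Suzuki coupling to give 1-[2-(4-methoxyphenyl)ethyl]-3,5-bis[(4-methoxybenzyl)oxy]benzene A3, both benzyl groups would then be shifted by acid from oxygen to the ring carbons next to the arm to give 4,6-bis(4-methoxybenzyl)-5-[2-(4-methoxyphenyl)ethyl]benzene-1,3-diol A4, and the three methyl ethers would be cut with BBr3.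
Its weakest operation would be the twofold acid-induced O-to-C shift of the benzyl groups: it has no precedent as a planned double transposition, and the freed cation could equally attack the carbon between the two oxygens, an anisole ring or another molecule, so the 4,5,6-pattern of the core would be left to chance on the most advanced material.
The second would be the BBr3 cleavage in the same flask: hours of excess strong Lewis acid on 4-hydroxybenzyl-substituted resorcinols, which can lose or exchange such benzyl groups by retro-Friedel-Crafts reaction, with nothing left to repair at the last stage.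

**Plan of the new route**
The central ring is not bought but made last, from carbon chains that already carry all three arms.
Enabling feature: the mirror plane through C2-H and C5 of the central ring. Ring atoms C4-C3(OH)-C2(H)-C1(OH)-C6 with both 4-hydroxybenzyl arms are the chain of a symmetric 1,7-diarylheptane-3,5-dione (a 1,3-diol flanking a bare CH is an enolised β-diketone), and C5, para to C2 and free of oxygen, is a carbonyl carbon that has lost its oxygen in an aldol condensation.
Cuts: ring bonds C5-C6 (aldol) and C4-C5 (acylation) give that diketone and a cinnamoyl unit; the two ArCH2-CH2 bonds of the diketone go back to acetylacetone and two equivalents of one benzylic chloride.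
Ring order: the three outer rings come with the starting materials; the resorcinol ring arises in the key step as a [5+1] benzannulation modelled on the stilbene and bibenzyl synthase ring closure.
The weak operations do not occur: both benzyl arms are fixed to sp3 carbons before any arene exists, and the phenols travel as benzyl ethers that leave under H2 in the step that also saturates the bridge, so no acid meets the finished skeleton.

Key step: step 3

Remark: the target is achiral; the stereocentres that appear on the way (one in triketone 8, up to three in aldol 9) are formed without control and are erased on aromatisation.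

Step 1
Reactants: 1 pentane-2,4-dione (acetylacetone); 2 4-(benzyloxy)benzyl chloride (2.0 equiv)
Product: 4 1,7-bis[4-(benzyloxy)phenyl]heptane-3,5-dione, via monoalkylated diketone 3 (not isolated)
Conditions: LiN(i-Pr)2 (LDA, 2.1 equiv), THF, 0 °C; 2 (1.0 equiv), 0 °C; LiN(i-Pr)2 (1.1 equiv), 0 °C; 2 (1.0 equiv), 0 °C to rt; 1 M HCl
Reagents that add atoms: 4-(benzyloxy)benzyl chloride (2), ClCc1ccc(OCc2ccccc2)cc1
Why: Twofold terminal C-alkylation of a β-diketone dianion: in each round the extra equivalent of LiN(i-Pr)2 removes a proton from a terminal carbon of the lithium enolate, that carbanion is far more nucleophilic than the enolate carbon and displaces chloride from 2 by SN2, and the second deprotonation should take the remaining methyl group of 3 (less hindered and more acidic than its CH2), which places the two arms on the future ring carbons C4 and C6 before any ring exists; no stereocentre is formed.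

Step 2
Reactants: 5 4-(benzyloxy)benzaldehyde; 6 diethyl {2-[methoxy(methyl)amino]-2-oxoethyl}phosphonate (1.1 equiv)
Product: 7 (2E)-3-[4-(benzyloxy)phenyl]-N-methoxy-N-methylprop-2-enamide
Conditions: NaH (1.1 equiv), THF, 0 °C; 5, 0 °C to rt
Reagents that add atoms: diethyl {2-[methoxy(methyl)amino]-2-oxoethyl}phosphonate (6), CCOP(=O)(CC(=O)N(C)OC)OCC
Why: Horner-Wadsworth-Emmons olefination: the sodium phosphonate carbanion adds to the non-enolisable aromatic aldehyde and the stabilised, reversibly formed adduct should collapse to the E-enamide, with the benzyl ether inert; no stereocentre is formed.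

Step 3
Reactants: 4 1,7-bis[4-(benzyloxy)phenyl]heptane-3,5-dione (1.1 equiv); 7 (2E)-3-[4-(benzyloxy)phenyl]-N-methoxy-N-methylprop-2-enamide (1.0 equiv)
Product: 10 4,6-bis[4-(benzyloxy)benzyl]-5-{(E)-2-[4-(benzyloxy)phenyl]ethenyl}benzene-1,3-diol, via styryl triketone 8 (not isolated), via cyclic aldol 9 (not isolated)
Conditions: 4, LiN(i-Pr)2 (2.3 equiv), THF, −78 to 0 °C; 7, −78 to 0 °C; 1 M HCl, 0 °C, extraction; crude 8, 2 M aq KOH (5 equiv), MeOH/THF (degassed, argon), rt to 40 °C; 1 M HCl to pH 3
Reagents that add atoms: (2E)-3-[4-(benzyloxy)phenyl]-N-methoxy-N-methylprop-2-enamide (7), CON(C)C(=O)/C=C/c1ccc(OCc2ccccc2)cc1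
Why: The dianion of 4 (central carbon and one terminal CH2 lithiated) adds through its terminal carbanion to the amide carbonyl of 7, the chelated N-methoxy-N-methyl tetrahedral adduct survives until the acid quench and then releases triketone 8, and in aqueous methanolic KOH the terminal enolate carbon C8 of 8 adds to its C3 ketone, after which loss of water from aldol 9 and enolisation give the arene. The closest known reaction types are the terminal acylation of β-diketone dianions and the base-induced aldol cyclisation of 3,5,7-triketones to 5-substituted resorcinols, the laboratory counterpart of the stilbene and bibenzyl synthase ring closure. The central ring closes by the C8–C3 bond of 8 (C6–C5 of the target) in a 6-(enolendo)-exo-trig aldol condensation, the C4–C5 bond of the target having been made in the acylation, and aromatisation makes the closure irreversible. The stereocentre of 8 and those of 9 are formed without control and vanish on aromatisation, and the E double bond is carried over from 7 and is saturated in step 4, so no stereochemical element needs control. The selectivity needed is the direction of the aldol, and the substrate secures it because the cinnamoyl carbonyl has no sp3 α-hydrogen, so C8 is the only carbon able to close a six-membered carbocycle, whereas a saturated 3-arylpropanoyl unit would offer a second aldol leading to the 2,4-dibenzyl isomer. Conjugate closures by oxygen or by the central carbon onto the styryl β-carbon, which the 4-benzyloxy group makes a poor acceptor, should be reversible in base and drain into the aromatic product, and the aryl benzyl ethers are inert to both stages.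

Step 4
Reactants: 10 4,6-bis[4-(benzyloxy)benzyl]-5-{(E)-2-[4-(benzyloxy)phenyl]ethenyl}benzene-1,3-diol
Product: 11 4,6-bis(4-hydroxybenzyl)-5-[2-(4-hydroxyphenyl)ethyl]benzene-1,3-diol
Conditions: H2 (1 atm), Pd/C (10% palladium on carbon), EtOAc/MeOH 1:1, rt
Reagents that add atoms: none
Why: Heterogeneous hydrogenation and hydrogenolysis over palladium on carbon: the stilbene double bond is saturated and the three aryl benzyl ethers are cleaved in one operation under neutral conditions, while the diarylmethane C–C bonds, the arene rings and the free phenols should be untouched at one atmosphere and room temperature; no stereocentre is formed.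

**Compound list**
1 | pentane-2,4-dione (acetylacetone) | CC(=O)CC(C)=O | starting material
2 | 4-(benzyloxy)benzyl chloride | ClCc1ccc(OCc2ccccc2)cc1 | starting material
3 | 6-[4-(benzyloxy)phenyl]hexane-2,4-dione | CC(=O)CC(=O)CCc1ccc(OCc2ccccc2)cc1 | intermediate
4 | 1,7-bis[4-(benzyloxy)phenyl]heptane-3,5-dione | O=C(CCc1ccc(OCc2ccccc2)cc1)CC(=O)CCc1ccc(OCc2ccccc2)cc1 | intermediate
5 | 4-(benzyloxy)benzaldehyde | O=Cc1ccc(OCc2ccccc2)cc1 | starting material
6 | diethyl {2-[methoxy(methyl)amino]-2-oxoethyl}phosphonate | CCOP(=O)(CC(=O)N(C)OC)OCC | starting material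
7 | (2E)-3-[4-(benzyloxy)phenyl]-N-methoxy-N-methylprop-2-enamide | CON(C)C(=O)/C=C/c1ccc(OCc2ccccc2)cc1 | intermediate
8 | (1E)-1,9-bis[4-(benzyloxy)phenyl]-4-[4-(benzyloxy)benzyl]non-1-ene-3,5,7-trione (racemic) | O=C(/C=C/c1ccc(OCc2ccccc2)cc1)C(Cc1ccc(OCc2ccccc2)cc1)C(=O)CC(=O)CCc1ccc(OCc2ccccc2)cc1 | intermediate
9 | 4,6-bis[4-(benzyloxy)benzyl]-5-{(E)-2-[4-(benzyloxy)phenyl]ethenyl}-5-hydroxycyclohexane-1,3-dione (mixture of diastereomers) | O=C1CC(=O)C(Cc2ccc(OCc3ccccc3)cc2)C(O)(/C=C/c2ccc(OCc3ccccc3)cc2)C1Cc1ccc(OCc2ccccc2)cc1 | intermediate
10 | 4,6-bis[4-(benzyloxy)benzyl]-5-{(E)-2-[4-(benzyloxy)phenyl]ethenyl}benzene-1,3-diol | Oc1cc(O)c(Cc2ccc(OCc3ccccc3)cc2)c(/C=C/c2ccc(OCc3ccccc3)cc2)c1Cc1ccc(OCc2ccccc2)cc1 | intermediate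
11 | 4,6-bis(4-hydroxybenzyl)-5-[2-(4-hydroxyphenyl)ethyl]benzene-1,3-diol (CNP0326726.0, achiral) | Oc1ccc(CCc2c(Cc3ccc(O)cc3)c(O)cc(O)c2Cc2ccc(O)cc2)cc1 | target

Total steps: 4. Longest linear sequence: 3 steps (steps 1, 3, 4); step 2 is a one-step branch.

**Steps most likely to fail**

Step 3 (key step). What may go wrong: conjugate addition of the dianion of 4 to the β-carbon of 7 in place of addition to the amide carbonyl, so that the triketone is not formed. Fallback (sets out from 4 and 7, comes back to the route at 8): 7 would be reduced with i-Bu2AlH in THF at −78 °C to (2E)-3-[4-(benzyloxy)phenyl]prop-2-enal F1. The dianion of 4 would add at −78 °C to the aldehyde carbonyl of F1, for which carbonyl addition of a lithium carbanion is the rule, to give (1E)-1,9-bis[4-(benzyloxy)phenyl]-4-[4-(benzyloxy)benzyl]-3-hydroxynon-1-ene-5,7-dione F2. MnO2 in CH2Cl2 would oxidise the allylic alcohol of F2 to triketone 8, which would then be closed with KOH as in the second stage of step 3.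

Step 1. What may go wrong: loss of site control in the second deprotonation and proton transfer between mono- and dianions, leading to mixtures of under-, over- and wrongly benzylated diketones that are hard to separate. Fallback (sets out from 1 and 5, comes back to the route at 4): 1 and two equivalents of 5 would be condensed at the two methyl groups of the boron-chelated diketone (B2O3, B(On-Bu)3, catalytic n-BuNH2, EtOAc, 70 °C; then dilute HCl) to (1E,6E)-1,7-bis[4-(benzyloxy)phenyl]hepta-1,6-diene-3,5-dione F3. The two enone double bonds of F3 would be hydrogenated over Pd/C in the presence of 2,2′-bipyridine, an additive that suppresses hydrogenolysis of aryl benzyl ethers, to give 4.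

Step 4. What may go wrong: hydrogenolysis stalling at partly benzylated phenols as the polar product adsorbs on the catalyst, or air oxidation of the electron-rich polyphenol during a prolonged run. Fallback (sets out from 10, comes back to the route at 11): the double bond would first be reduced with diimide (p-toluenesulfonyl hydrazide, NaOAc, THF/H2O, reflux) to 4,6-bis[4-(benzyloxy)benzyl]-5-{2-[4-(benzyloxy)phenyl]ethyl}benzene-1,3-diol F4. The three benzyl ethers of F4 would then be cleaved with BCl3 in CH2Cl2 at −78 °C in the presence of pentamethylbenzene, which traps the benzyl cations before they can attack the resorcinol ring, to give 11.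

**Further compounds**
F1 | step 3 | (2E)-3-[4-(benzyloxy)phenyl]prop-2-enal | O=C/C=C/c1ccc(OCc2ccccc2)cc1
F2 | step 3 | (1E)-1,9-bis[4-(benzyloxy)phenyl]-4-[4-(benzyloxy)benzyl]-3-hydroxynon-1-ene-5,7-dione | OC(/C=C/c1ccc(OCc2ccccc2)cc1)C(Cc1ccc(OCc2ccccc2)cc1)C(=O)CC(=O)CCc1ccc(OCc2ccccc2)cc1
F3 | step 1 | (1E,6E)-1,7-bis[4-(benzyloxy)phenyl]hepta-1,6-diene-3,5-dione | O=C(/C=C/c1ccc(OCc2ccccc2)cc1)CC(=O)/C=C/c1ccc(OCc2ccccc2)cc1
F4 | step 4 | 4,6-bis[4-(benzyloxy)benzyl]-5-{2-[4-(benzyloxy)phenyl]ethyl}benzene-1,3-diol | Oc1cc(O)c(Cc2ccc(OCc3ccccc3)cc2)c(CCc2ccc(OCc3ccccc3)cc2)c1Cc1ccc(OCc2ccccc2)cc1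
A1 | direct plan | 5-bromobenzene-1,3-diol | Oc1cc(O)cc(Br)c1
A2 | direct plan | 1-bromo-3,5-bis[(4-methoxybenzyl)oxy]benzene | COc1ccc(COc2cc(Br)cc(OCc3ccc(OC)cc3)c2)cc1
A3 | direct plan | 1-[2-(4-methoxyphenyl)ethyl]-3,5-bis[(4-methoxybenzyl)oxy]benzene | COc1ccc(CCc2cc(OCc3ccc(OC)cc3)cc(OCc3ccc(OC)cc3)c2)cc1
A4 | direct plan | 4,6-bis(4-methoxybenzyl)-5-[2-(4-methoxyphenyl)ethyl]benzene-1,3-diol | COc1ccc(CCc2c(Cc3ccc(OC)cc3)c(O)cc(O)c2Cc2ccc(OC)cc2)cc1
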